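## The problem

Labdane numbering is used throughout: ring A is C1–C5 and C10, ring B is C5–C10, the side chain is C11–C16, C17 is the methyl on C8, C18 and C19 are on C4, and C20 is on C10.

- Target 31 is a trans-decalin that carries a tetrahydrofuran spiro at C9 (O–C9–C11–C12–C13) and, spiro to that at C13, a 2,3-dihydrofuran (C13–C14=C15–O–C16). Ring B has three neighbouring oxygenated carbons: the C6 ketone, the equatorial 7β-acetate, and the axial 8β-hydroxyl with its equatorial methyl C17.
- C5 and C10 fix the decalin and can steer ring B. The axial C10 methyl covers the β face of C8 and C9, and together with the axial C4 methyl it covers the β face of C6.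
- C13 is two methylene groups away from the ring and cannot be steered by it, so it needs a reagent-controlled step.
- The hard atom is C9. It is fully substituted, sits next to quaternary C10, and its oxygen is axial and anti to the C10 methyl. A carbon nucleophile adding to a C9 ketone would take that face and leave oxygen on the wrong one, so the C9–C11 bond should exist first and oxygen should arrive as the nucleophile.
- Three groups are fragile. Acid ionises the allylic C13–O bond of the spiro enol ether and the dihydrofuran goes on to a furan. The β-hydroxy ketone can undergo retro-aldol cleavage or dehydration, and the α-acetoxy ketone can epimerise or shift its acyl group. The dihydrofuran is therefore unveiled last and under base.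
- The feature that opens the key step: with C17 temporarily removed, a C8 carbonyl can be enolised toward C9. The C8=C9 enol ether is then the most electron-rich group in the molecule, and a hydroxyl on C13 sits four atoms from C9. One-electron oxidation makes C9 the electrophile for a five-membered ring closure from the α face.

## Retrosynthesis

**Dihydrofuran (31 ⇐ 30 ⇐ 28).** The enol ether is cut at C14=C15 back to lactol 30, and 30 to the C15 aldehyde 29, which comes from ozonolysis of a terminal alkene in 28. An allyl group on C13 thus stands for C14–C15 through the whole route. Unlike an acetal it needs no acid to unveil, and it tolerates bases, organometallics and the anode. The forward steps must be non-acidic.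

**C7 acetate (27 ⇐ 25 ⇐ 23).** The C7–O bond is cut. Direct oxidation of a C6 enolate would put oxygen on the open α face, which gives the wrong (axial) epimer. The enol acetate 25 is epoxidised on that same α face, and the thermal acyl shift in epoxide 26 then delivers the acetate to C7 with inversion, that is on the β face. The precursor 23 lacks one stereocentre and one oxygen.

**Ring B oxygens (23 ⇐ 22 ⇐ 21 ⇐ 19 ⇐ 18).** C8–C17 is cut (methyl Grignard on the C8 ketone), then C6–O (conjugate borylation of enone 19 and oxidation), then the C6=C7 double bond (dehydrogenation of 18). The C8 carbonyl left by the key step is the single handle for all three operations. Conjugate borylation is chosen over hydroboration or osmylation because it leaves the allyl group alone.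

**Key disconnection (18 ⇐ 17).** The O–C9 bond is cut. The precursor 17 has no spiro centre: C9 is the sp2 carbon of a silyl enol ether and the oxygen is a tertiary alcohol on C13. The forward reaction must oxidise only the enol ether and add oxygen anti to the C10 methyl. A tert-butyldimethylsilyl enol ether is chosen because it has to survive a Grignard reagent, chromatography and methanol in the cell.

**Allyl group and enol ether (17 ⇐ 15 + 16; 15 ⇐ 14).** C14–C15 is cut: vinylmagnesium bromide 16 opens the 2,2-disubstituted epoxide of 15 at its CH2 terminus. The enol ether is made before this step, from ketone 14. In that order it hides the C8 carbonyl from the Grignard reagent, and the tertiary alcohol appears only after all silylations are done. This solves two chemoselectivity problems without extra steps.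

**C13 stereocentre (14 ⇐ 13 ⇐ 12).** The C13–O bond is cut by Sharpless epoxidation of the 2-substituted allylic alcohol 12. This is reagent control at a centre the ring cannot influence, and the precursor has no side-chain stereocentre.

**C12–C13 bond (12 ⇐ 7 + 9; 9 ⇐ 8).** An sp3–sp2 Negishi coupling joins the primary iodide 7 to the silylated 2-bromoallyl alcohol 9. An alkylzinc is chosen because it tolerates the C8 ketone.

**Decalin (7 ⇐ 6 ⇐ 5 ⇐ 4 ⇐ 3 ⇐ 2 ⇐ 1).** (+)-Sclareolide 1 supplies C1–C12 with C5, C10 and the C9–C11 bond correct. Its lactone is reduced, C17 is cut off by dehydration and ozonolysis, and C12 becomes the iodide. C17 returns in step 16 with the opposite C8 configuration, which sclareolide does not have.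

## Roads not taken

**Alternative 1: quinone Diels–Alder.**
- Cut: C1–C10 and C4–C5 of ring A.
- Forward step: a chiral titanium binaphtholate Lewis acid (from TiCl2(OiPr)2) activates 2,6-dimethyl-1,4-benzoquinone A1, and 4-methylpenta-1,3-diene A2 adds to give the cis-fused enedione A3.
- Merits: two C–C bonds and quaternary C10 form in one enantioselective step from achiral materials. A3 already has the C6 and C9 carbonyls and the C7=C8 alkene with C17 in place. This is better than the chosen route, which removes C17 (steps 3–4) and spends steps 14–17 restoring it and oxidising C6.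
- Weak points: A2 carries a Z-methyl on its reacting terminus and reaches the s-cis form reluctantly. The ring fusion comes out cis and must be epimerised at C5. The extra C2=C3 alkene has to be removed. Above all, C9 is a ketone in A3: a carbon nucleophile bringing C11 would add anti to the C10 methyl and put oxygen on the β face, the opposite of the target.
- Comparison: this road is shorter to an oxidised ring B. The chosen plan sets against it a chiral-pool decalin that already has the C9–C11 bond, and a key step that adds oxygen, not carbon, to the open face of C9.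

**Alternative 2: radical bicyclisation onto a spiro-furanone.**
- Cut: C4–C5 and C9–C10.
- Forward step: hydrogen-atom transfer from Fe(acac)3 and a silane to a terminal 1,1-disubstituted alkene gives the C4 radical, which closes ring A at C5. The C10 radical then adds to C9 of a furanone and closes ring B, giving A4.
- Merits: both carbocycles and two quaternary carbons form at once. The C6 oxygen, the C8 carbinol and the C13 spiro centre are already present, so ring B needs no later oxidation. In that respect it beats steps 14–19 of the chosen route.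
- Weak points: the second bond joins two fully substituted carbons. C5, C10 and C9 are set in one step from a flexible chain, with no clear bias for placing the C9 oxygen anti to the C10 methyl. The acyclic precursor needs C6, C8 and C13 set separately. The C12 ketone must be deleted and the butanolide reduced to the dihydrofuran beside the ring B carbonyls.
- Comparison: this road is more convergent. The chosen plan sets against it that only one stereocentre (C9) is made in the key step, under control of the adjacent C10 methyl, while C5 and C10 come from sclareolide.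

**Alternative 3: dichloroketene cycloaddition.**
- Cut: C13–C14 and C15–C16.
- Forward step: dichloroketene A6, made in situ, adds across the exocyclic C13=C16 enol ether A5 to give the spiro dichlorocyclobutanone A7. Ring expansion, dechlorination, reduction and dehydration would follow.
- Merits: the spiro C13 and both C14 and C15 arrive in one step with reliable regiochemistry. No terminal alkene is carried, so ring B could be oxidised with osmium or borane reagents that the allyl group of the chosen route forbids.
- Weak points: C13 is set by facial selectivity on an exocyclic alkene whose faces differ only through distant ring B substituents. A5 is an acid-labile 2-methylene-tetrahydrofuran. Most important, A5 already contains the C9–O bond, so this cut does not address C9 at all.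
- Comparison: this road is freer in ring B chemistry. The chosen plan sets against it reagent control at C13 (step 9) and the use of the same C13 oxygen to solve C9; its price is the three-step unveiling at the end.

Key step: step 13

Remarks on the chemistry:
- All compounds belong to the normal labdane series (5α-H, 10β-methyl).
- Lactol 30 is expected as a mixture of C15 anomers, so C15 is left undefined in its SMILES.
- The C13 descriptor changes between R and S along the route only because substituent priorities change; the spatial arrangement is that of the target from step 9 on.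

## Route

Step 1
Reactants: 1 (+)-sclareolide
Product: 2 13,14,15,16-tetranorlabdane-8α,12-diol
Conditions: LiAlH4, THF, 0 °C to reflux; then H2O, aq NaOH
Reagents that add atoms: none
Why: Hydride reduction of the lactone gives the primary C12 alcohol and frees the 8α tertiary alcohol; no stereocentre is touched.

Step 2
Reactants: 2 13,14,15,16-tetranorlabdane-8α,12-diol
Product: 3 8α-hydroxy-13,14,15,16-tetranorlabdan-12-yl acetate
Conditions: Ac2O, pyridine, 0 to 23 °C
Reagents that add atoms: acetic anhydride, CC(=O)OC(C)=O
Why: Acetylation of the primary hydroxyl only; without an acyl-transfer catalyst the hindered tertiary hydroxyl does not react. The ester prevents ether closure between C8 and C12 in the next step.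

Step 3
Reactants: 3 8α-hydroxy-13,14,15,16-tetranorlabdan-12-yl acetate
Product: 4 13,14,15,16-tetranorlabd-8(17)-en-12-yl acetate
Conditions: SOCl2, pyridine, CH2Cl2, −78 °C
Reagents that add atoms: none
Why: Dehydration through the chlorosulfite (E2). The equatorial C8–O bond has no antiperiplanar ring hydrogen, while the axial C17 methyl can always align one, so the exocyclic alkene should dominate at low temperature.

Step 4
Reactants: 4 13,14,15,16-tetranorlabd-8(17)-en-12-yl acetate
Product: 5 8-oxo-13,14,15,16,17-pentanorlabdan-12-yl acetate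
Conditions: O3, CH2Cl2/MeOH, −78 °C; then Me2S, −78 to 23 °C
Reagents that add atoms: ozone, [O-][O+]=O
Why: Ozonolysis with reductive work-up cleaves C8=C17 to the C8 ketone. Endocyclic alkene isomers from step 3 give ring-opened products that are removed here; C9 keeps its equatorial side chain.

Step 5
Reactants: 5 8-oxo-13,14,15,16,17-pentanorlabdan-12-yl acetate
Product: 6 12-hydroxy-13,14,15,16,17-pentanorlabdan-8-one
Conditions: K2CO3, MeOH, 23 °C
Reagents that add atoms: none
Why: Base-catalysed transesterification removes the acetate; the equatorial C9 side chain is already the stable arrangement.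

Step 6
Reactants: 6 12-hydroxy-13,14,15,16,17-pentanorlabdan-8-one
Product: 7 12-iodo-13,14,15,16,17-pentanorlabdan-8-one
Conditions: I2, PPh3, imidazole, CH2Cl2, 0 to 23 °C
Reagents that add atoms: iodine, II
Why: Appel-type iodination converts the primary alcohol to the iodide by SN2 under near-neutral conditions that leave the enolisable ketone alone.

Step 7
Reactants: 8 2-bromoprop-2-en-1-ol
Product: 9 (2-bromoprop-2-enyloxy)trimethylsilane
Conditions: Me3SiCl, Et3N, CH2Cl2, 0 °C
Reagents that add atoms: chlorotrimethylsilane, C[Si](C)(C)Cl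
Why: Silylation masks the O–H during the organozinc coupling; the group is removed again in the work-up of step 8.

Step 8
Reactants: 7 12-iodo-13,14,15,16,17-pentanorlabdan-8-one; 9 (2-bromoprop-2-enyloxy)trimethylsilane
Product: 12 16-hydroxy-15,17-dinorlabd-13(14)-en-8-one, via alkylzinc iodide 10 (not isolated), via trimethylsilyl ether 11 (not isolated)
Conditions: Zn dust (activated by BrCH2CH2Br and Me3SiCl), LiCl, THF, 35 °C; then 9, Pd(dppf)Cl2 (5 mol %), THF, 45 °C; then K2CO3, MeOH, 0 °C
Reagents that add atoms: none
Why: Negishi cross-coupling. Zinc inserts into the primary C–I bond to give an alkylzinc that tolerates the ketone, and the wide-bite-angle palladium catalyst favours reductive elimination over β-hydride elimination. Carbonate methanolysis then removes the trimethylsilyl group.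

Step 9
Reactants: 12 16-hydroxy-15,17-dinorlabd-13(14)-en-8-one
Product: 13 (13R)-13,14-epoxy-16-hydroxy-15,17-dinorlabdan-8-one
Conditions: Ti(OiPr)4 (10 mol %), D-(−)-diethyl tartrate (12 mol %), t-BuOOH, 4 Å molecular sieves, CH2Cl2, −20 °C
Reagents that add atoms: tert-butyl hydroperoxide, CC(C)(C)OO
Why: Sharpless asymmetric epoxidation. The titanium tartrate binds the allylic alkoxide and delivers oxygen to one alkene face; D-(−)-tartrate gives the (R)-2-substituted glycidol, as it does with 2-methylprop-2-en-1-ol. C13 is set here under reagent control.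

Step 10
Reactants: 13 (13R)-13,14-epoxy-16-hydroxy-15,17-dinorlabdan-8-one
Product: 14 (13S)-16-(tert-butyldimethylsilyloxy)-13,14-epoxy-15,17-dinorlabdan-8-one
Conditions: t-BuMe2SiCl, imidazole, DMF, 0 to 23 °C
Reagents that add atoms: tert-butyldimethylsilyl chloride, CC(C)(C)[Si](C)(C)Cl
Why: Silylation of the primary alcohol prevents Payne rearrangement under the basic steps that follow and later keeps this oxygen out of the cyclisation.

Step 11
Reactants: 14 (13S)-16-(tert-butyldimethylsilyloxy)-13,14-epoxy-15,17-dinorlabdan-8-one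
Product: 15 (13S)-8,16-bis(tert-butyldimethylsilyloxy)-13,14-epoxy-15,17-dinorlabd-8-ene
Conditions: LiN(SiMe3)2 (0.95 equiv), THF, −78 to 23 °C; then t-BuMe2SiCl, DMPU, −78 to 0 °C
Reagents that add atoms: tert-butyldimethylsilyl chloride, CC(C)(C)[Si](C)(C)Cl
Why: Thermodynamic enolate formation and O-silylation. With slightly less than one equivalent of base the lithium enolates equilibrate through the remaining ketone toward the tetrasubstituted C8=C9 enolate. Attack of the enolate carbon on the epoxide would need a four-membered closure at a quaternary carbon or a 5-endo opening, both disfavoured.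

Step 12
Reactants: 15 (13S)-8,16-bis(tert-butyldimethylsilyloxy)-13,14-epoxy-15,17-dinorlabd-8-ene; 16 vinylmagnesium bromide
Product: 17 (13S)-8,16-bis(tert-butyldimethylsilyloxy)-15-methylidene-17-norlabd-8-en-13-ol
Conditions: CuI (20 mol %), THF, −30 to 0 °C; aq NH4Cl/NH3 work-up
Reagents that add atoms: none
Why: Copper-catalysed SN2 opening of the 2,2-disubstituted epoxide at its CH2 terminus. The C13–O bond is not touched, so the configuration from step 9 is kept. The silyl enol ether shields C8 from the Grignard reagent.

Step 13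
Reactants: 17 (13S)-8,16-bis(tert-butyldimethylsilyloxy)-15-methylidene-17-norlabd-8-en-13-ol
Product: 18 (13S)-16-(tert-butyldimethylsilyloxy)-9α,13-epoxy-15-methylidene-17-norlabdan-8-one
Conditions: reticulated vitreous carbon anode, Pt cathode, undivided cell, constant current (8 mA, about 2.2 F/mol), LiClO4 (0.1 M), MeOH/CH2Cl2 1:4, 2,6-lutidine, 23 °C
Reagents that add atoms: none
Why: Anodic coupling of an enol ether radical cation with a tethered alcohol, a known route to tetrahydrofurans with a tetrasubstituted ether carbon. The tetrasubstituted silyl enol ether is by far the most easily oxidised group, so the anode removes one electron from it while the terminal alkene and the silyl ether stay untouched. The C13 hydroxyl adds to C9, the carbon remote from the silyloxy group, in a 5-exo-trig closure that forms O–C9 and the tetrahydrofuran; 2,6-lutidine takes the proton. The C8 radical is oxidised again to a silyloxocarbenium ion, and methanol removes the silyl group to leave the ketone. The new stereocentre C9 is controlled by the axial C10 methyl: oxygen approaches the planar C9 from the opposite α face and forms an axial bond, so C11 ends equatorial as in the target. The step needs ring closure to outrun capture by methanol, which the five-membered transition state secures, and the buffered medium keeps the enol ether from solvolysis.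

Step 14
Reactants: 18 (13S)-16-(tert-butyldimethylsilyloxy)-9α,13-epoxy-15-methylidene-17-norlabdan-8-one
Product: 19 (13S)-16-(tert-butyldimethylsilyloxy)-9α,13-epoxy-15-methylidene-17-norlabd-6-en-8-one
Conditions: LiN(iPr)2, THF, −78 °C; then PhS(Cl)=N-t-Bu, −78 °C
Reagents that add atoms: none
Why: One-pot ketone dehydrogenation by the sulfinimidoyl chloride method. C7 is the only enolisable position; the enolate attacks sulfur and syn-elimination at low temperature gives the C6=C7 enone.

Step 15
Reactants: 19 (13S)-16-(tert-butyldimethylsilyloxy)-9α,13-epoxy-15-methylidene-17-norlabd-6-en-8-one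
Product: 21 (13S)-16-(tert-butyldimethylsilyloxy)-9α,13-epoxy-6α-hydroxy-15-methylidene-17-norlabdan-8-one, via C6 pinacol boronate 20 (not isolated)
Conditions: B2pin2, CuCl (5 mol %), NaOt-Bu (10 mol %), Xantphos (5 mol %), MeOH, THF, 23 °C; then NaBO3·4H2O, THF/H2O, 23 °C
Reagents that add atoms: sodium perborate, B(=O)O[O-].[Na+]
Why: Copper-catalysed conjugate borylation of the enone, then C–B oxidation with retention. Boron adds to C6 from the α face because the axial methyls on C4 and C10 cover the β face. The isolated terminal alkene is not borylated, and the C6 configuration is erased in step 17.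

Step 16
Reactants: 21 (13S)-16-(tert-butyldimethylsilyloxy)-9α,13-epoxy-6α-hydroxy-15-methylidene-17-norlabdan-8-one
Product: 22 (13S)-16-(tert-butyldimethylsilyloxy)-9α,13-epoxy-15-methylidenelabdane-6α,8β-diol
Conditions: MeMgBr, CeCl3, THF, −78 to 0 °C
Reagents that add atoms: methylmagnesium bromide, C[Mg]Br
Why: Cerium-promoted Grignard addition, which suppresses enolisation. The axial C10 methyl blocks the β face of C8, so methyl enters equatorially from the α face and the hydroxyl ends axial (8β). Nucleophiles behave this way with 5α-oxygenated 6-oxo steroids, the closest model for a ketone flanked by an axial α-oxygen and a 1,3-axial methyl.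

Step 17
Reactants: 22 (13S)-16-(tert-butyldimethylsilyloxy)-9α,13-epoxy-15-methylidenelabdane-6α,8β-diol
Product: 23 (13S)-16-(tert-butyldimethylsilyloxy)-9α,13-epoxy-8β-hydroxy-15-methylidenelabdan-6-one
Conditions: Dess–Martin periodinane, NaHCO3, CH2Cl2, 0 to 23 °C
Reagents that add atoms: none
Why: Dess–Martin oxidation of the secondary C6 alcohol under buffered, non-basic conditions avoids retro-aldol cleavage or dehydration of the new β-hydroxy ketone; the tertiary alcohol is inert.

Step 18
Reactants: 23 (13S)-16-(tert-butyldimethylsilyloxy)-9α,13-epoxy-8β-hydroxy-15-methylidenelabdan-6-one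
Product: 25 (13S)-16-(tert-butyldimethylsilyloxy)-9α,13-epoxy-15-methylidene-8β-(trimethylsilyloxy)labd-6-en-6-yl acetate, via trimethylsilyl ether 24 (not isolated)
Conditions: LiN(SiMe3)2 (1.05 equiv), Me3SiCl (1.05 equiv), THF, −78 to 0 °C; then LiN(SiMe3)2 (1.5 equiv), −78 to −40 °C; then Ac2O, −78 °C
Reagents that add atoms: chlorotrimethylsilane, C[Si](C)(C)Cl; acetic anhydride, CC(=O)OC(C)=O
Why: The tertiary alkoxide is silylated first. Kinetic deprotonation then occurs at C7, because C5–H is buried between two quaternary carbons, and O-acylation of the lithium enolate gives the C6=C7 enol acetate.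

Step 19
Reactants: 25 (13S)-16-(tert-butyldimethylsilyloxy)-9α,13-epoxy-15-methylidene-8β-(trimethylsilyloxy)labd-6-en-6-yl acetate
Product: 27 (13S)-7β-acetoxy-16-(tert-butyldimethylsilyloxy)-9α,13-epoxy-15-methylidene-8β-(trimethylsilyloxy)labdan-6-one, via epoxy acetate 26 (not isolated)
Conditions: dimethyldioxirane, acetone/CH2Cl2, −20 to 0 °C; evaporate; then toluene, 110 °C
Reagents that add atoms: dimethyldioxirane, CC1(C)OO1
Why: The electron-rich enol acetate is epoxidised from the α face, since the β face is blocked by the axial C4 and C10 methyls and the 8β-silyloxy group. Thermal enol ester epoxide rearrangement then shifts the acetoxy group from C6 to C7 with inversion through a five-membered acyloxonium-type transition state. The acetate therefore arrives on the β face (equatorial) and C6 becomes the ketone.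

Step 20
Reactants: 27 (13S)-7β-acetoxy-16-(tert-butyldimethylsilyloxy)-9α,13-epoxy-15-methylidene-8β-(trimethylsilyloxy)labdan-6-one
Product: 28 (13S)-7β-acetoxy-9α,13-epoxy-8β,16-dihydroxy-15-methylidenelabdan-6-one
Conditions: HF·pyridine, pyridine, THF, 0 to 23 °C
Reagents that add atoms: none
Why: Buffered fluoride cleaves both silyl ethers and spares the acetate and the β-hydroxy ketone.

Step 21
Reactants: 28 (13S)-7β-acetoxy-9α,13-epoxy-8β,16-dihydroxy-15-methylidenelabdan-6-one
Product: 30 (13S)-7β-acetoxy-9α,13:15,16-diepoxy-8β,15-dihydroxylabdan-6-one (lactol; both C15 anomers), via aldehyde 29 (not isolated)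
Conditions: O3, CH2Cl2, −78 °C; then Me2S, −78 to 23 °C
Reagents that add atoms: ozone, [O-][O+]=O
Why: Ozonolysis of the only alkene with reductive work-up; the C15 aldehyde is captured at once by the C16 hydroxyl as the five-membered lactol.

Step 22
Reactants: 30 (13S)-7β-acetoxy-9α,13:15,16-diepoxy-8β,15-dihydroxylabdan-6-one
Product: 31 (13S)-7β-acetoxy-9α,13:15,16-diepoxy-8β-hydroxylabd-14-en-6-one (CNP0284584.1)
Conditions: MeSO2Cl, Et3N, CH2Cl2, −20 to 40 °C
Reagents that add atoms: none
Why: Mesylation of the lactol hydroxyl and base-induced elimination through the oxocarbenium ion give the 2,3-dihydrofuran; only C14 has hydrogens to lose and the hindered tertiary 8β-hydroxyl is not sulfonylated. Basic conditions protect the acid-labile spiro enol ether.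

## Compound list

1 | (+)-sclareolide | C[C@]12CCCC([C@@H]1CC[C@@]3([C@@H]2CC(=O)O3)C)(C)C | starting material
2 | 13,14,15,16-tetranorlabdane-8α,12-diol | C1C[C@H]2C(C)(C)CCC[C@]2(C)[C@@H](CCO)[C@]1(C)O | intermediate
3 | 8α-hydroxy-13,14,15,16-tetranorlabdan-12-yl acetate | C1C[C@H]2C(C)(C)CCC[C@]2(C)[C@@H](CCOC(C)=O)[C@]1(C)O | intermediate
4 | 13,14,15,16-tetranorlabd-8(17)-en-12-yl acetate | C1C[C@H]2C(C)(C)CCC[C@]2(C)[C@@H](CCOC(C)=O)C1=C | intermediate
5 | 8-oxo-13,14,15,16,17-pentanorlabdan-12-yl acetate | C1C[C@H]2C(C)(C)CCC[C@]2(C)[C@@H](CCOC(C)=O)C1=O | intermediate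
6 | 12-hydroxy-13,14,15,16,17-pentanorlabdan-8-one | C1C[C@H]2C(C)(C)CCC[C@]2(C)[C@@H](CCO)C1=O | intermediate
7 | 12-iodo-13,14,15,16,17-pentanorlabdan-8-one | C1C[C@H]2C(C)(C)CCC[C@]2(C)[C@@H](CCI)C1=O | intermediate
8 | 2-bromoprop-2-en-1-ol | OCC(Br)=C | starting material
9 | (2-bromoprop-2-enyloxy)trimethylsilane | C=C(Br)CO[Si](C)(C)C | intermediate
10 | (8-oxo-13,14,15,16,17-pentanorlabdan-12-yl)zinc iodide | C1C[C@H]2C(C)(C)CCC[C@]2(C)[C@@H](CC[Zn]I)C1=O | intermediate
11 | 16-(trimethylsilyloxy)-15,17-dinorlabd-13(14)-en-8-one | C1C[C@H]2C(C)(C)CCC[C@]2(C)[C@@H](CCC(=C)CO[Si](C)(C)C)C1=O | intermediate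
12 | 16-hydroxy-15,17-dinorlabd-13(14)-en-8-one | C1C[C@H]2C(C)(C)CCC[C@]2(C)[C@@H](CCC(=C)CO)C1=O | intermediate
13 | (13R)-13,14-epoxy-16-hydroxy-15,17-dinorlabdan-8-one | C1C[C@H]2C(C)(C)CCC[C@]2(C)[C@@H](CC[C@@]3(CO)CO3)C1=O | intermediate
14 | (13S)-16-(tert-butyldimethylsilyloxy)-13,14-epoxy-15,17-dinorlabdan-8-one | C1C[C@H]2C(C)(C)CCC[C@]2(C)[C@@H](CC[C@@]3(CO[Si](C)(C)C(C)(C)C)CO3)C1=O | intermediate
15 | (13S)-8,16-bis(tert-butyldimethylsilyloxy)-13,14-epoxy-15,17-dinorlabd-8-ene | C1C[C@H]2C(C)(C)CCC[C@]2(C)C(CC[C@@]3(CO[Si](C)(C)C(C)(C)C)CO3)=C1O[Si](C)(C)C(C)(C)C | intermediate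
16 | vinylmagnesium bromide | C=C[Mg]Br | starting material
17 | (13S)-8,16-bis(tert-butyldimethylsilyloxy)-15-methylidene-17-norlabd-8-en-13-ol | C1C[C@H]2C(C)(C)CCC[C@]2(C)C(CC[C@](O)(CC=C)CO[Si](C)(C)C(C)(C)C)=C1O[Si](C)(C)C(C)(C)C | intermediate
18 | (13S)-16-(tert-butyldimethylsilyloxy)-9α,13-epoxy-15-methylidene-17-norlabdan-8-one | C1C[C@H]2C(C)(C)CCC[C@]2(C)[C@@]2(CC[C@](CC=C)(CO[Si](C)(C)C(C)(C)C)O2)C1=O | intermediate
19 | (13S)-16-(tert-butyldimethylsilyloxy)-9α,13-epoxy-15-methylidene-17-norlabd-6-en-8-one | C1=C[C@H]2C(C)(C)CCC[C@]2(C)[C@@]2(CC[C@](CC=C)(CO[Si](C)(C)C(C)(C)C)O2)C1=O | intermediate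
20 | (13S)-16-(tert-butyldimethylsilyloxy)-9α,13-epoxy-15-methylidene-6α-(4,4,5,5-tetramethyl-1,3,2-dioxaborolan-2-yl)-17-norlabdan-8-one | C1[C@H](B3OC(C)(C)C(C)(C)O3)[C@H]2C(C)(C)CCC[C@]2(C)[C@@]2(CC[C@](CC=C)(CO[Si](C)(C)C(C)(C)C)O2)C1=O | intermediate
21 | (13S)-16-(tert-butyldimethylsilyloxy)-9α,13-epoxy-6α-hydroxy-15-methylidene-17-norlabdan-8-one | C1[C@H](O)[C@H]2C(C)(C)CCC[C@]2(C)[C@@]2(CC[C@](CC=C)(CO[Si](C)(C)C(C)(C)C)O2)C1=O | intermediate
22 | (13S)-16-(tert-butyldimethylsilyloxy)-9α,13-epoxy-15-methylidenelabdane-6α,8β-diol | C1[C@H](O)[C@H]2C(C)(C)CCC[C@]2(C)[C@@]2(CC[C@](CC=C)(CO[Si](C)(C)C(C)(C)C)O2)[C@@]1(C)O | intermediate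
23 | (13S)-16-(tert-butyldimethylsilyloxy)-9α,13-epoxy-8β-hydroxy-15-methylidenelabdan-6-one | C1C(=O)[C@H]2C(C)(C)CCC[C@]2(C)[C@@]2(CC[C@](CC=C)(CO[Si](C)(C)C(C)(C)C)O2)[C@@]1(C)O | intermediate
24 | (13S)-16-(tert-butyldimethylsilyloxy)-9α,13-epoxy-15-methylidene-8β-(trimethylsilyloxy)labdan-6-one | C1C(=O)[C@H]2C(C)(C)CCC[C@]2(C)[C@@]2(CC[C@](CC=C)(CO[Si](C)(C)C(C)(C)C)O2)[C@@]1(C)O[Si](C)(C)C | intermediate
25 | (13S)-16-(tert-butyldimethylsilyloxy)-9α,13-epoxy-15-methylidene-8β-(trimethylsilyloxy)labd-6-en-6-yl acetate | C1=C(OC(C)=O)[C@H]2C(C)(C)CCC[C@]2(C)[C@@]2(CC[C@](CC=C)(CO[Si](C)(C)C(C)(C)C)O2)[C@@]1(C)O[Si](C)(C)C | intermediate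
26 | (13S)-16-(tert-butyldimethylsilyloxy)-6α,7α:9α,13-diepoxy-15-methylidene-8β-(trimethylsilyloxy)labdan-6β-yl acetate | O1[C@@H]2[C@@]1(OC(C)=O)[C@H]3C(C)(C)CCC[C@]3(C)[C@@]3(CC[C@](CC=C)(CO[Si](C)(C)C(C)(C)C)O3)[C@@]2(C)O[Si](C)(C)C | intermediate
27 | (13S)-7β-acetoxy-16-(tert-butyldimethylsilyloxy)-9α,13-epoxy-15-methylidene-8β-(trimethylsilyloxy)labdan-6-one | CC(=O)O[C@H]1C(=O)[C@H]2C(C)(C)CCC[C@]2(C)[C@@]2(CC[C@](CC=C)(CO[Si](C)(C)C(C)(C)C)O2)[C@@]1(C)O[Si](C)(C)C | intermediate
28 | (13S)-7β-acetoxy-9α,13-epoxy-8β,16-dihydroxy-15-methylidenelabdan-6-one | CC(=O)O[C@H]1C(=O)[C@H]2C(C)(C)CCC[C@]2(C)[C@@]2(CC[C@](CC=C)(CO)O2)[C@@]1(C)O | intermediate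
29 | (13S)-7β-acetoxy-9α,13-epoxy-8β,16-dihydroxy-6-oxolabdan-15-al | CC(=O)O[C@H]1C(=O)[C@H]2C(C)(C)CCC[C@]2(C)[C@@]2(CC[C@](CC=O)(CO)O2)[C@@]1(C)O | intermediate
30 | (13S)-7β-acetoxy-9α,13:15,16-diepoxy-8β,15-dihydroxylabdan-6-one (both C15 anomers) | CC(=O)O[C@H]1C(=O)[C@H]2C(C)(C)CCC[C@]2(C)[C@@]2(CC[C@@]3(CC(O)OC3)O2)[C@@]1(C)O | intermediate
31 | (13S)-7β-acetoxy-9α,13:15,16-diepoxy-8β-hydroxylabd-14-en-6-one (CNP0284584.1) | CC(=O)O[C@H]1C(=O)[C@H]2C(C)(C)CCC[C@]2(C)[C@@]2(CC[C@@]3(C=COC3)O2)[C@@]1(C)O | target

## Step count and least certain steps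

Total: 22 steps. Longest linear sequence: 21 steps (steps 1–6 and 8–22, from 1 to 31); step 7 is a one-step side branch.

**Step 13 (key step).** The most likely failure is capture of the radical cation by methanol, or loss of the silyl group, before the hindered tertiary alcohol reaches the fully substituted C9; both partners are tertiary, which goes beyond the usual cases. The fallback replaces the radical cation by a polar two-step sequence from 17. N-Bromosuccinimide at −78 °C brominates the enol ether on the α face to give (13S)-9α-bromo-16-(tert-butyldimethylsilyloxy)-13-hydroxy-15-methylidene-17-norlabdan-8-one F1. Silver-assisted ionisation of the tertiary bromide (AgOTf, a hindered pyridine base, CH2Cl2) then lets the C13 hydroxyl close onto C9 from the same α face, which returns to 18.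

**Step 11.** The risk is incomplete regiocontrol in the enolisation: the C7 enolate may persist beside the more crowded C8=C9 enolate. The fallback removes the choice. From 14, kinetic enolisation at C7 and the dehydrogenation of step 14 give the enone (13S)-16-(tert-butyldimethylsilyloxy)-13,14-epoxy-15,17-dinorlabd-6-en-8-one F2. Its only α-hydrogen is now at C9, so deprotonation and silylation give the cross-conjugated diene (13S)-8,16-bis(tert-butyldimethylsilyloxy)-13,14-epoxy-15,17-dinorlabda-6,8-diene F3. Copper-catalysed opening with 16 gives (13S)-8,16-bis(tert-butyldimethylsilyloxy)-15-methylidene-17-norlabda-6,8-dien-13-ol F4, and anodic oxidation of F4 closes the ether at C9 and leaves the enone, returning to the route at 19.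

**Step 15.** Borylation may be slow at C6, which is flanked by the C4 and C10 quaternary carbons, and the terminal alkene may then start to compete. The fallback from 19 is nucleophilic epoxidation (t-BuOOH, DBU) from the α face to (13S)-16-(tert-butyldimethylsilyloxy)-6α,7α:9α,13-diepoxy-15-methylidene-17-norlabdan-8-one F5, then reductive cleavage of the C7–O bond with SmI2 (THF/MeOH, −78 °C), which gives 21.

**Step 16.** The polar effect of the axial C9–O bond may erode facial selectivity by drawing the nucleophile to the β face, or the β-hydroxy ketone may be enolised. The fallback from 21 uses a reversible addition that prefers an equatorial C–C bond: dimethylsulfoxonium methylide (Me3S(O)I, NaH, DMSO) gives the spiro-epoxide (13S)-16-(tert-butyldimethylsilyloxy)-8β,17:9α,13-diepoxy-15-methylidenelabdan-6α-ol F6. LiBHEt3 opens it at the CH2 carbon and returns to 22.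

**Step 19.** The terminal alkene may be epoxidised in competition, or the epoxy acetate may rearrange by the acid-catalysed path with retention, which would give the 7α-acetate. The fallback from 23 goes through a Rubottom oxidation and relies on thermodynamics.
- Me3SiOTf and Et3N give the bis-silyl compound (13S)-16-(tert-butyldimethylsilyloxy)-9α,13-epoxy-15-methylidene-6,8β-bis(trimethylsilyloxy)labd-6-ene F7.
- m-Chloroperbenzoic acid (NaHCO3), then brief K2CO3/MeOH, gives (13S)-16-(tert-butyldimethylsilyloxy)-9α,13-epoxy-7α-hydroxy-15-methylidene-8β-(trimethylsilyloxy)labdan-6-one F8.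
- Acetylation (Ac2O, DMAP, pyridine) gives the axial acetate (13S)-7α-acetoxy-16-(tert-butyldimethylsilyloxy)-9α,13-epoxy-15-methylidene-8β-(trimethylsilyloxy)labdan-6-one F9.
- DBU equilibrates F9 through the C6 enol to the equatorial 7β-acetate, which is free of the 1,3-diaxial contact with the C9 oxygen; this returns to 27.

## Further compounds

F1 | step 13 | (13S)-9α-bromo-16-(tert-butyldimethylsilyloxy)-13-hydroxy-15-methylidene-17-norlabdan-8-one | C1C[C@H]2C(C)(C)CCC[C@]2(C)[C@@](Br)(CC[C@](O)(CC=C)CO[Si](C)(C)C(C)(C)C)C1=O
F2 | step 11 | (13S)-16-(tert-butyldimethylsilyloxy)-13,14-epoxy-15,17-dinorlabd-6-en-8-one | C1=C[C@H]2C(C)(C)CCC[C@]2(C)[C@@H](CC[C@@]3(CO[Si](C)(C)C(C)(C)C)CO3)C1=O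
F3 | step 11 | (13S)-8,16-bis(tert-butyldimethylsilyloxy)-13,14-epoxy-15,17-dinorlabda-6,8-diene | C1=C[C@H]2C(C)(C)CCC[C@]2(C)C(CC[C@@]3(CO[Si](C)(C)C(C)(C)C)CO3)=C1O[Si](C)(C)C(C)(C)C
F4 | step 11 | (13S)-8,16-bis(tert-butyldimethylsilyloxy)-15-methylidene-17-norlabda-6,8-dien-13-ol | C1=C[C@H]2C(C)(C)CCC[C@]2(C)C(CC[C@](O)(CC=C)CO[Si](C)(C)C(C)(C)C)=C1O[Si](C)(C)C(C)(C)C
F5 | step 15 | (13S)-16-(tert-butyldimethylsilyloxy)-6α,7α:9α,13-diepoxy-15-methylidene-17-norlabdan-8-one | O1[C@@H]2[C@H]1[C@H]3C(C)(C)CCC[C@]3(C)[C@@]3(CC[C@](CC=C)(CO[Si](C)(C)C(C)(C)C)O3)C2=O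
F6 | step 16 | (13S)-16-(tert-butyldimethylsilyloxy)-8β,17:9α,13-diepoxy-15-methylidenelabdan-6α-ol | C1[C@H](O)[C@H]2C(C)(C)CCC[C@]2(C)[C@@]2(CC[C@](CC=C)(CO[Si](C)(C)C(C)(C)C)O2)[C@]13CO3
F7 | step 19 | (13S)-16-(tert-butyldimethylsilyloxy)-9α,13-epoxy-15-methylidene-6,8β-bis(trimethylsilyloxy)labd-6-ene | C1=C(O[Si](C)(C)C)[C@H]2C(C)(C)CCC[C@]2(C)[C@@]2(CC[C@](CC=C)(CO[Si](C)(C)C(C)(C)C)O2)[C@@]1(C)O[Si](C)(C)C
F8 | step 19 | (13S)-16-(tert-butyldimethylsilyloxy)-9α,13-epoxy-7α-hydroxy-15-methylidene-8β-(trimethylsilyloxy)labdan-6-one | O[C@@H]1C(=O)[C@H]2C(C)(C)CCC[C@]2(C)[C@@]2(CC[C@](CC=C)(CO[Si](C)(C)C(C)(C)C)O2)[C@@]1(C)O[Si](C)(C)C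
F9 | step 19 | (13S)-7α-acetoxy-16-(tert-butyldimethylsilyloxy)-9α,13-epoxy-15-methylidene-8β-(trimethylsilyloxy)labdan-6-one | CC(=O)O[C@@H]1C(=O)[C@H]2C(C)(C)CCC[C@]2(C)[C@@]2(CC[C@](CC=C)(CO[Si](C)(C)C(C)(C)C)O2)[C@@]1(C)O[Si](C)(C)C
A1 | alternative 1 | 2,6-dimethyl-1,4-benzoquinone | CC1=CC(=O)C=C(C)C1=O
A2 | alternative 1 | 4-methylpenta-1,3-diene | C=CC=C(C)C
A3 | alternative 1 | cis-fused 4,4,8,10-tetramethyldecalin-2,7-diene-6,9-dione | O=C1C=C(C)C(=O)[C@@]2(C)CC=CC(C)(C)[C@@H]12
A4 | alternative 2 | 12-oxo-9,13-epoxy decalin with spiro butanolide (6-methoxymethyl ether, 8-ol) | C1[C@H](OCOC)[C@H]2C(C)(C)CCC[C@]2(C)[C@@]2(CC(=O)[C@@]3(CC(=O)OC3)O2)[C@@]1(C)O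
A5 | alternative 3 | 6,8-bis(tert-butyldimethylsilyloxy) decalin with spiro 2-methylenetetrahydrofuran at C9 | C1[C@H](O[Si](C)(C)C(C)(C)C)[C@H]2C(C)(C)CCC[C@]2(C)[C@@]2(CCC(=C)O2)[C@H]1O[Si](C)(C)C(C)(C)C
A6 | alternative 3 | dichloroketene | ClC(Cl)=C=O
A7 | alternative 3 | bis-spiro 2,2-dichlorocyclobutanone | C1[C@H](O[Si](C)(C)C(C)(C)C)[C@H]2C(C)(C)CCC[C@]2(C)[C@@]2(CC[C@]3(CC(=O)C3(Cl)Cl)O2)[C@H]1O[Si](C)(C)C(C)(C)C
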